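A closed, stirred vessel of constant volume is charged with substrate and held at one temperature for the run, and the question is what share of the finished products is target.

| flask | substrate | temperature | time |
|---|---|---|---|
| dusk | 0.40 M | 125 °C | 25 min |
| summer | 0.40 M | 100 °C | 25 min |
| winter | 0.40 M | 75 °C | 25 min |
| spring | 0.40 M | 50 °C | 25 min |

    intermediate A → side product B (k1 = 0.00360 s⁻¹, Ea1 = 121 kJ mol⁻¹)
    intermediate A ⇌ intermediate B (K2 = 0.45, k2 = 0.0443 s⁻¹, Ea2 = 98.0 kJ mol⁻¹, ΔH2 = −23.0 kJ mol⁻¹)
    substrate → target (k3 = 0.00498 s⁻¹, Ea3 = 106 kJ mol⁻¹)
    target ⇌ isomer of the product (K4 = 0.766, k4 = 0.0148 s⁻¹, Ea4 = 90.0 kJ mol⁻¹, ΔH4 = −28.0 kJ mol⁻¹)
    substrate → side product A (k5 = 0.00441 s⁻¹, Ea5 = 118 kJ mol⁻¹)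
    substrate → intermediate A (k6 = 0.0100 s⁻¹, Ea6 = 118 kJ mol⁻¹)
    (constants at 100 °C)

- the constants hold at 100 °C; other temperatures follow from the activation energies and enthalpies

* which flask leads in share of target in all that became target or side product A or side product B or isomer of the product ("all alike" within 1.5 percentage points) (dusk / summer / winter / spring / all alike)
* share of target in all that became target or side product A or side product B or isomer of the product, dusk
* share of target in all that became target or side product A or side product B or isomer of the product, summer
* share of target in all that became target or side product A or side product B or isomer of the product, winter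
* share of target in all that became target or side product A or side product B or isomer of the product, spring

Ines reckons as if the run were long against every step. Her share S is the fraction of substrate that goes to target, k3/(k3+k5+k6), times the fraction that equilibrium leaves as target, 1/(1+K4), with the constants taken at the temperature of the flask. K2 and K4 are here the ratios of intermediate B to intermediate A and of isomer to target.

For summer she has grounds. The substrate half-life of 0.596 min is shorter than the run of 25 min. In summer intermediate A turns into intermediate B at 0.0443 s⁻¹, faster than it goes on to side product B at 0.00360 s⁻¹, so side product B drains the pair through the fraction 1/(1+K2) that stands as intermediate A, with a half-life of 4.65 min, again shorter than the run. Her S is 14.5% for summer and 14.9% for dusk. For spring it is 9.43%.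

Tom disputes that spring figure. In the spring flask the substrate half-life is 177 min, longer than the run, so he expects kinetic control. Side product B lies behind a further step, so he counts target against side product A, whose selectivity factor k3/k5 is 2.05 in spring. Target made in a steady stream has stood on average for half the run, and it leaks to the isomer at a forward constant of 0.00998 min⁻¹ in spring. His share is therefore e = [k3/(k3+k5)]·exp(−k4·t/2), which gives 59.4% for spring. This early share is the quantity I carry on, and I commit to it for spring.

The early share takes the leak to the isomer as one-way, and I use it roughly for winter. Its early share, a rough 15.0%, is already lower than that of spring. My ranking therefore puts spring first.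

The forecast gave 14.9%, 14.8%, 25.3% and 57% for dusk, summer, winter and spring, the last lower than my figure, and named spring as leader, on the ground that “target makes up most of what has formed and spring leads”.

The simulation gives 14.9%, 14.8%, 25.3% and 59.4% in that order, so spring leads. The spring flask has reached a conversion of 9.33%, and Ines keeps the hot flasks, where substrate stands at 0% in dusk and 0% in summer. Carried to a longer spring run of 43.7 min, the early share becomes 54.1%, which is 5.3 percentage points lower than at 25 min. The simulated spring share has moved by about that much at that time.

In a flask like spring kept at 25 °C, the early share is 74.4%. The computed flask gives 74.4%, with 99.7% of its substrate left.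

(The numbers of this flask are invented; the result is computed.)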